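A direct plan would C-prenylate 5-methoxyresorcinol to A1, mono-acylate A1 with (R)-2-methylbutanoic acid and shift the acyl group to carbon to reach ketone A2. It would build pyrone A3 from a pentan-3-one enol ether and malonyl dichloride, and would join A2 and A3 through formaldehyde by way of the pyrone methide A4. Its weakest steps would be:
(a) the C-prenylation: nothing in 5-methoxyresorcinol would steer the allyl cation between the two hydroxyls and away from the carbon next to OMe, from oxygen or from a second entry, and acid would close the product to a chroman;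
(b) the methylene coupling: one CH2 electrophile would face two carbon nucleophiles, so A4 would also be taken by A3 (bis-pyrone), and this would be the last step, run on both finished fragments;
(c) the handle steps: storing A4 in a masked form and mono-acylating the symmetric diol A1 used in excess would cost operations and add no skeletal bond.

**Plan of the new route**
Retrosynthetic cuts, in order: pyrone C3–C4 and O1–C2 (pyrone made last, by acyl transfer from an aryl lactone); the aryl–C(=O) bond (acyl shift from the neighbouring oxygen); then benzene bonds C1–C2, C2–C3 and C4–C5 (C1 bears the bridge), made together in a cyclobutenone/siloxyalkyne benzannulation.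
Rings arise in the order cyclobutenone, benzene, six-membered lactone (temporary), pyrone; benzene and pyrone are never separate fragments to be joined.
Enabling feature: the benzene ring carries three oxygens of different fate (two OH, one OMe) alternating with three different carbons; they map onto a ketene C=O, an ynol ether oxygen and the OMe of a 3-methoxycyclobutenone.
The phenol oxygen next to the CH2 bridge is 1,5 to the pyrone C2 carbonyl, a latent dihydrocoumarin, which lets the lactone act as protecting group, activating group and leaving group.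
Prenyl arrives on an alkyne carbon and the bridge CH2 inside a glutarate chain, so no arene is C-prenylated, no two rings are coupled through CH2 and no symmetric diol is desymmetrised.

Key step: step 4

Remark: cyclobutenone 5 is racemic and ketene dimer 23 is a racemic E/Z mixture; both are used as such, because all their stereo-elements become sp2 centres later. Each molecule of 23 is built from two molecules of propanoyl chloride 21.

Step 1
Reactants: 1 2-chloro-1,1-dimethoxyethane
Product: 2 methoxyethyne
Conditions: NaNH2 (3.1 equiv), liq. NH3, −33 °C; NH3 evaporated; cold aq. NaCl; distilled (bp 23 °C) into Et2O at −20 °C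
Reagents that add atoms: none
Why: Twofold base-induced elimination (HCl and MeOH) of the chloroacetal gives sodium methoxyacetylide, which water protonates to the volatile ynol ether; this is the classical alkoxyacetylene synthesis and forms no stereocentre.

Step 2
Reactants: 2 methoxyethyne; 3 methyl 5-chloro-5-oxopentanoate
Product: 5 methyl 3-(2-methoxy-4-oxocyclobut-2-en-1-yl)propanoate (racemic), via methyl 5-oxopent-4-enoate 4 (not isolated)
Conditions: 2 (3 equiv), Et3N (1.2 equiv), Et2O, −20 → 20 °C, slow addition of 3, closed vessel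
Reagents that add atoms: none
Why: Et3N dehydrochlorinates 3 to the aldoketene 4, which undergoes the known [2+2] cycloaddition of ketenes with alkoxyacetylenes: the nucleophilic CH terminus of 2 bonds to the ketene carbonyl carbon, so that OMe ends on C3 and the ester chain on C4 of the cyclobutenone; the C4 centre forms racemic and is erased in step 4.

Step 3
Reactants: 6 ethyl 4-methylpent-3-enoate
Product: 9 triisopropyl[(5-methylhex-4-en-1-yn-1-yl)oxy]silane, via lithium 1,1-dibromo-5-methylhexa-1,4-dien-2-olate 7 (not isolated), via lithium 5-methylhex-4-en-1-yn-1-olate 8 (not isolated)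
Conditions: CH2Br2 (2.2 equiv), lithium 2,2,6,6-tetramethylpiperidide (2.1 equiv), THF, −78 °C; LiN(SiMe3)2; n-BuLi, −78 → 25 °C; i-Pr3SiCl, −78 → 0 °C
Reagents that add atoms: dibromomethane, BrCBr; chlorotriisopropylsilane, CC(C)[Si](Cl)(C(C)C)C(C)C
Why: Kowalski ester homologation stopped at the ynolate stage: LiCHBr2 adds to the ester, the dibromo ketone enolate 7 undergoes bromine–lithium exchange and 1,2-shift of the alkyl group to ynolate 8, and the bulky chlorosilane silylates oxygen to give a distillable siloxyalkyne; the low temperature should keep the beta,gamma-alkene from moving into conjugation, and no stereocentre is involved.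

Step 4
Reactants: 5 methyl 3-(2-methoxy-4-oxocyclobut-2-en-1-yl)propanoate; 9 triisopropyl[(5-methylhex-4-en-1-yn-1-yl)oxy]silane
Product: 15 5-methoxy-8-(3-methylbut-2-en-1-yl)-7-(triisopropylsilyloxy)-3,4-dihydro-2H-chromen-2-one, via methyl 5-methoxy-7-oxohepta-4,6-dienoate 10 (not isolated), via methyl 5-methoxy-5-[3-(3-methylbut-2-en-1-yl)-4-oxo-2-(triisopropylsilyloxy)cyclobut-2-en-1-yl]pent-4-enoate 11 (not isolated), via methyl 5-methoxy-8-(3-methylbut-2-en-1-yl)-9-oxo-7-(triisopropylsilyloxy)nona-4,6,8-trienoate 12 (not isolated), via methyl 3-[6-methoxy-3-(3-methylbut-2-en-1-yl)-2-oxo-4-(triisopropylsilyloxy)cyclohexa-3,5-dien-1-yl]propanoate 13 (not isolated), via methyl 3-[2-hydroxy-6-methoxy-3-(3-methylbut-2-en-1-yl)-4-(triisopropylsilyloxy)phenyl]propanoate 14 (not isolated)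
Conditions: 9 (1.2 equiv), toluene (0.5 M), 110 °C, sealed tube; then DBU (0.1 equiv), 110 °C, MeOH removed by slow distillation with toluene
Reagents that add atoms: none
Why: Danheiser benzannulation: on heating, cyclobutenone 5 opens in a four-electron electrocyclic reaction to vinylketene 10, which adds siloxyalkyne 9 in a [2+2] cycloaddition to 11; 11 opens to dienylketene 12, whose six-electron electrocyclisation joins the ketene carbon to the chain-bearing carbon, and dienone 13 tautomerises to phenol 14. The closest known reaction type is the thermal benzannulation of cyclobutenones with trialkylsiloxyalkynes to resorcinol monosilyl ethers; the 3-methoxy group of 5 supplies the third oxygen. The benzene ring is therefore closed by a pericyclic cascade ([2+2], four-electron opening, six-electron closure), and the lactone ring by 6-exo-trig attack of the new phenol oxygen on the side-chain ester under DBU, driven by removal of methanol. No stereocentre is formed, and the racemic centre of 5 is erased on aromatisation. The step needs regiocontrol in the [2+2] event: the polarisation of ynol ether and ketene sends the prenyl-bearing alkyne carbon to the ketene carbonyl carbon, which fixes prenyl between the ketene-derived OH and the silyloxy group, while OMe and the chain arrive already joined in 5. The free phenol, flanked by prenyl and the chain, should be too hindered to be acylated by 10, yet it sits next to the only ester it can reach.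

Step 5
Reactants: 15 5-methoxy-8-(3-methylbut-2-en-1-yl)-7-(triisopropylsilyloxy)-3,4-dihydro-2H-chromen-2-one; 16 (2R)-2-methylbutanoic acid
Product: 19 5-methoxy-8-(3-methylbut-2-en-1-yl)-2-oxo-3,4-dihydro-2H-chromen-7-yl (2R)-2-methylbutanoate, via (2R)-2-methylbutanoyl chloride 17 (not isolated), via 7-hydroxy-5-methoxy-8-(3-methylbut-2-en-1-yl)-3,4-dihydro-2H-chromen-2-one 18 (not isolated)
Conditions: 16, (COCl)2 (1.05 equiv), DMF (cat.), CH2Cl2, 0 → 20 °C, evaporated; 15, Bu4NF (1.05 equiv), THF, −40 °C; then 17 (1.2 equiv), −40 → 0 °C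
Reagents that add atoms: none
Why: Fluoride cleaves the aryl silyl ether, and the tetrabutylammonium phenoxide of 18 is acylated on oxygen by acid chloride 17, which is made without amine base so that no ketene can form and the (R) centre is carried over; the other phenolic oxygen is locked in the lactone, so only one ester can result.

Step 6
Reactants: 19 5-methoxy-8-(3-methylbut-2-en-1-yl)-2-oxo-3,4-dihydro-2H-chromen-7-yl (2R)-2-methylbutanoate
Product: 20 7-hydroxy-5-methoxy-6-[(2R)-2-methylbutanoyl]-8-(3-methylbut-2-en-1-yl)-3,4-dihydro-2H-chromen-2-one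
Conditions: hν (254 nm, low-pressure Hg lamp), degassed cyclohexane/EtOAc 9:1 (5 mM), quartz flow coil, 20 °C
Reagents that add atoms: none
Why: Photo-Fries rearrangement: homolysis of the ArO–C(O) bond and recombination of the radical pair in the solvent cage at C6, the only unsubstituted ortho carbon (C8 bears prenyl, the para carbon C4a is quaternary), then tautomerisation to the hydrogen-bonded o-hydroxy ketone; the acyl radical should recombine far faster than it loses CO and no acid or base meets the alpha-hydrogen, so the (R) centre should be retained, while the lactone C–O bond can only re-close if it is cleaved.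

Step 7
Reactants: 21 propanoyl chloride (two molecules per molecule of 23)
Product: 23 4-ethylidene-3-methyloxetan-2-one (racemic, E/Z mixture), via prop-1-en-1-one 22 (not isolated)
Conditions: Et3N (1.05 equiv per acid chloride), Et2O, 0 → 35 °C; filtered; distilled
Reagents that add atoms: propanoyl chloride, CCC(=O)Cl
Why: Dehydrochlorination of propanoyl chloride gives methylketene 22, and two molecules of 22 (hence two of 21, the second supplying the other C3O half of the product) dimerise head-to-tail by [2+2] cycloaddition to the beta-lactone (aldoketene dimerisation); the product is racemic and an E/Z mixture, which is irrelevant because both elements vanish in step 8.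

Step 8
Reactants: 20 7-hydroxy-5-methoxy-6-[(2R)-2-methylbutanoyl]-8-(3-methylbut-2-en-1-yl)-3,4-dihydro-2H-chromen-2-one; 23 4-ethylidene-3-methyloxetan-2-one
Product: 25 3-{[2,4-dihydroxy-6-methoxy-5-[(2R)-2-methylbutanoyl]-3-(3-methylbut-2-en-1-yl)phenyl]methyl}-6-ethyl-4-hydroxy-5-methyl-2H-pyran-2-one, via 7-hydroxy-5-methoxy-6-[(2R)-2-methylbutanoyl]-8-(3-methylbut-2-en-1-yl)-3-(2-methyl-3-oxopentanoyl)-3,4-dihydro-2H-chromen-2-one 24 (not isolated)
Conditions: LiN(SiMe3)2 (2.2 equiv), THF, −78 °C, 30 min; 23 (1.3 equiv), −78 → 0 °C; 20 °C, 2 h; 1 M HCl, 0 °C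
Reagents that add atoms: none
Why: Proposed new method: LiN(SiMe3)2 should deprotonate the phenol and then the lactone CH2, which as part of an aryl ester is by far the most acidic C–H (the ketone alpha-CH lies next to a phenoxide and between two ortho substituents and should stay untouched at −78 °C); the ester enolate should attack the strained enol-lactone carbonyl of ketene dimer 23, whose ring opens to an ethyl ketone enolate and so delivers the whole 2-methyl-3-oxopentanoyl unit to C3 (24) without a second equivalent of base; the enolate oxygen of the new 1,3-diketone then attacks the aryl lactone carbonyl 6-exo-trig and expels the phenoxide, which forms the aromatic 4-hydroxy-2-pyrone and frees the ortho-phenol in one event; the closest known reaction type is the base-mediated C-acetoacetylation of active methylene compounds by diketene with closure to 4-hydroxy-6-methyl-2-pyrones, together with the usual lactonisation of 3,5-dioxo esters; no stereocentre is formed (the centres of 23 and C3 become sp2) and the (R) centre is not enolised.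

**Compound list**
1 | 2-chloro-1,1-dimethoxyethane | COC(CCl)OC | starting material
2 | methoxyethyne | COC#C | intermediate
3 | methyl 5-chloro-5-oxopentanoate | COC(=O)CCCC(=O)Cl | starting material
4 | methyl 5-oxopent-4-enoate (ketene) | COC(=O)CCC=C=O | intermediate
5 | methyl 3-(2-methoxy-4-oxocyclobut-2-en-1-yl)propanoate (racemic) | COC(=O)CCC1C(OC)=CC1=O | intermediate
6 | ethyl 4-methylpent-3-enoate | CCOC(=O)CC=C(C)C | starting material
7 | lithium 1,1-dibromo-5-methylhexa-1,4-dien-2-olate | [Li+].[O-]C(=C(Br)Br)CC=C(C)C | intermediate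
8 | lithium 5-methylhex-4-en-1-yn-1-olate | [Li+].[O-]C#CCC=C(C)C | intermediate
9 | triisopropyl[(5-methylhex-4-en-1-yn-1-yl)oxy]silane | CC(C)=CCC#CO[Si](C(C)C)(C(C)C)C(C)C | intermediate
10 | methyl 5-methoxy-7-oxohepta-4,6-dienoate (vinylketene) | COC(=O)CCC=C(OC)C=C=O | intermediate
11 | methyl 5-methoxy-5-[3-(3-methylbut-2-en-1-yl)-4-oxo-2-(triisopropylsilyloxy)cyclobut-2-en-1-yl]pent-4-enoate | COC(=O)CCC=C(OC)C1C(O[Si](C(C)C)(C(C)C)C(C)C)=C(CC=C(C)C)C1=O | intermediate
12 | methyl 5-methoxy-8-(3-methylbut-2-en-1-yl)-9-oxo-7-(triisopropylsilyloxy)nona-4,6,8-trienoate (dienylketene) | COC(=O)CCC=C(OC)C=C(O[Si](C(C)C)(C(C)C)C(C)C)C(CC=C(C)C)=C=O | intermediate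
13 | methyl 3-[6-methoxy-3-(3-methylbut-2-en-1-yl)-2-oxo-4-(triisopropylsilyloxy)cyclohexa-3,5-dien-1-yl]propanoate | COC(=O)CCC1C(=O)C(CC=C(C)C)=C(O[Si](C(C)C)(C(C)C)C(C)C)C=C1OC | intermediate
14 | methyl 3-[2-hydroxy-6-methoxy-3-(3-methylbut-2-en-1-yl)-4-(triisopropylsilyloxy)phenyl]propanoate | COC(=O)CCc1c(O)c(CC=C(C)C)c(O[Si](C(C)C)(C(C)C)C(C)C)cc1OC | intermediate
15 | 5-methoxy-8-(3-methylbut-2-en-1-yl)-7-(triisopropylsilyloxy)-3,4-dihydro-2H-chromen-2-one | COc1cc(O[Si](C(C)C)(C(C)C)C(C)C)c(CC=C(C)C)c2OC(=O)CCc12 | intermediate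
16 | (2R)-2-methylbutanoic acid | CC[C@@H](C)C(=O)O | starting material
17 | (2R)-2-methylbutanoyl chloride | CC[C@@H](C)C(Cl)=O | intermediate
18 | 7-hydroxy-5-methoxy-8-(3-methylbut-2-en-1-yl)-3,4-dihydro-2H-chromen-2-one | COc1cc(O)c(CC=C(C)C)c2OC(=O)CCc12 | intermediate
19 | 5-methoxy-8-(3-methylbut-2-en-1-yl)-2-oxo-3,4-dihydro-2H-chromen-7-yl (2R)-2-methylbutanoate | CC[C@@H](C)C(=O)Oc1cc(OC)c2CCC(=O)Oc2c1CC=C(C)C | intermediate
20 | 7-hydroxy-5-methoxy-6-[(2R)-2-methylbutanoyl]-8-(3-methylbut-2-en-1-yl)-3,4-dihydro-2H-chromen-2-one | CC[C@@H](C)C(=O)c1c(O)c(CC=C(C)C)c2OC(=O)CCc2c1OC | intermediate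
21 | propanoyl chloride | CCC(=O)Cl | starting material
22 | prop-1-en-1-one (methylketene) | CC=C=O | intermediate
23 | 4-ethylidene-3-methyloxetan-2-one (racemic, E/Z mixture) | CC=C1OC(=O)C1C | intermediate
24 | 7-hydroxy-5-methoxy-6-[(2R)-2-methylbutanoyl]-8-(3-methylbut-2-en-1-yl)-3-(2-methyl-3-oxopentanoyl)-3,4-dihydro-2H-chromen-2-one | CCC(=O)C(C)C(=O)C1Cc2c(OC)c(C(=O)[C@H](C)CC)c(O)c(CC=C(C)C)c2OC1=O | intermediate
25 | 3-{[2,4-dihydroxy-6-methoxy-5-[(2R)-2-methylbutanoyl]-3-(3-methylbut-2-en-1-yl)phenyl]methyl}-6-ethyl-4-hydroxy-5-methyl-2H-pyran-2-one | CCc1oc(=O)c(Cc2c(O)c(CC=C(C)C)c(O)c(C(=O)[C@H](C)CC)c2OC)c(O)c1C | target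

Total step count: 8. Longest linear sequence: 6 steps (steps 1, 2, 4, 5, 6, 8).

**Steps most likely to fail**

Step 8. The enolate of 20 might take the acidic ring proton of 23, or the chelated phenoxide might be acylated on oxygen, instead of the C–C bond forming. The fallback sets out from 20 and returns at 24, adding the two propanoyl units one at a time by known Claisen chemistry. Compound 20 and N-methoxy-N-methylpropanamide with LiN(SiMe3)2 (THF, −78 °C) would give 7-hydroxy-5-methoxy-6-[(2R)-2-methylbutanoyl]-8-(3-methylbut-2-en-1-yl)-3-propanoyl-3,4-dihydro-2H-chromen-2-one F1. Me3SiOTf and Et3N (CH2Cl2, 0 °C) would convert the beta-keto lactone into its 1,3-bis(silyloxy)diene with the phenol silylated as well, (2R)-1-{5-methoxy-8-(3-methylbut-2-en-1-yl)-2,7-bis(trimethylsilyloxy)-3-[1-(trimethylsilyloxy)prop-1-en-1-yl]-4H-chromen-6-yl}-2-methylbutan-1-one F2. Propanoyl chloride (CH2Cl2, −78 → 20 °C, Me3SiOTf cat.) would acylate the diene terminus, and aqueous work-up would give 24, which closes to 25 as in step 8 (DBU if needed).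

Step 4. The donor-stabilised cyclobutenone might open so slowly that 9 isomerises to a silylketene, or the product phenol is acylated by 10, before the cascade ends. The fallback sets out from 3 and 9 and returns at 10; it makes the same vinylketene at 20 °C by elimination in place of ring opening. Compound 3 and the lithium enolate of tert-butyl acetate (2 equiv, from LiN(i-Pr)2, THF, −78 °C) would give 1-tert-butyl 7-methyl 3-oxoheptanedioate F3. O-Methylation (Me2SO4, K2CO3, acetone) would give 1-tert-butyl 7-methyl (2E)-3-methoxyhept-2-enedioate F4. CF3CO2H (CH2Cl2, 0 °C) would free (2E)-3,7-dimethoxy-7-oxohept-2-enoic acid F5, and (COCl)2 would convert it into methyl (5E)-7-chloro-5-methoxy-7-oxohept-5-enoate F6. Et3N in the presence of 9 would remove HCl across four atoms to give 10, and the route would continue through 11 to 15 at 60–80 °C.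

Step 6. The radical pair might escape the solvent cage (phenol 18 and loss of the acyl group), or light might be absorbed unproductively by the lactone ester and by the product. The fallback sets out from 15 and returns at 20, replacing the photochemical shift by a halogen–metal-exchange-triggered anionic Fries shift. Bu4NF/AcOH would give 18 as an isolated phenol. N-Bromosuccinimide (i-Pr2NH cat., CH2Cl2, −78 °C) would brominate C6, the only free ring carbon, to 6-bromo-7-hydroxy-5-methoxy-8-(3-methylbut-2-en-1-yl)-3,4-dihydro-2H-chromen-2-one F7. Esterification with 16 (N,N'-dicyclohexylcarbodiimide, 4-(dimethylamino)pyridine cat.) would give 6-bromo-5-methoxy-8-(3-methylbut-2-en-1-yl)-2-oxo-3,4-dihydro-2H-chromen-7-yl (2R)-2-methylbutanoate F8. n-BuLi (1.05 equiv, THF, −100 °C) would exchange bromine for lithium, and the aryllithium would take the neighbouring acyl group from oxygen to carbon to give 20.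

**Further compounds**
F1 | step 8 | 7-hydroxy-5-methoxy-6-[(2R)-2-methylbutanoyl]-8-(3-methylbut-2-en-1-yl)-3-propanoyl-3,4-dihydro-2H-chromen-2-one | CCC(=O)C1Cc2c(OC)c(C(=O)[C@H](C)CC)c(O)c(CC=C(C)C)c2OC1=O
F2 | step 8 | (2R)-1-{5-methoxy-8-(3-methylbut-2-en-1-yl)-2,7-bis(trimethylsilyloxy)-3-[1-(trimethylsilyloxy)prop-1-en-1-yl]-4H-chromen-6-yl}-2-methylbutan-1-one | CC=C(O[Si](C)(C)C)C1=C(O[Si](C)(C)C)Oc2c(CC=C(C)C)c(O[Si](C)(C)C)c(C(=O)[C@H](C)CC)c(OC)c2C1
F3 | step 4 | 1-tert-butyl 7-methyl 3-oxoheptanedioate | COC(=O)CCCC(=O)CC(=O)OC(C)(C)C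
F4 | step 4 | 1-tert-butyl 7-methyl (2E)-3-methoxyhept-2-enedioate | CC(C)(C)OC(=O)/C=C(/OC)CCCC(=O)OC
F5 | step 4 | (2E)-3,7-dimethoxy-7-oxohept-2-enoic acid | OC(=O)/C=C(/OC)CCCC(=O)OC
F6 | step 4 | methyl (5E)-7-chloro-5-methoxy-7-oxohept-5-enoate | ClC(=O)/C=C(/OC)CCCC(=O)OC
F7 | step 6 | 6-bromo-7-hydroxy-5-methoxy-8-(3-methylbut-2-en-1-yl)-3,4-dihydro-2H-chromen-2-one | COc1c(Br)c(O)c(CC=C(C)C)c2OC(=O)CCc12
F8 | step 6 | 6-bromo-5-methoxy-8-(3-methylbut-2-en-1-yl)-2-oxo-3,4-dihydro-2H-chromen-7-yl (2R)-2-methylbutanoate | CC[C@@H](C)C(=O)Oc1c(Br)c(OC)c2CCC(=O)Oc2c1CC=C(C)C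
A1 | direct plan | 5-methoxy-2-(3-methylbut-2-en-1-yl)benzene-1,3-diol | COc1cc(O)c(CC=C(C)C)c(O)c1
A2 | direct plan | (2R)-1-[2,4-dihydroxy-6-methoxy-3-(3-methylbut-2-en-1-yl)phenyl]-2-methylbutan-1-one | CC[C@@H](C)C(=O)c1c(O)c(CC=C(C)C)c(O)cc1OC
A3 | direct plan | 6-ethyl-4-hydroxy-5-methyl-2H-pyran-2-one | CCc1oc(=O)cc(O)c1C
A4 | direct plan | 6-ethyl-5-methyl-3-methylidene-2H-pyran-2,4(3H)-dione | CCC1=C(C)C(=O)C(=C)C(=O)O1
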